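Slowness is not what holds the target down in the oak run, which reads 47.4% after 2.50 h and 48.3% after 10.0 h. So we read each earlier run by the mean of its last 3 readings, taken as a concentration: 0.00999 M for oak, 0.0199 M for alder and 0.0204 M for ash.

| flask | starting material | partner A | partner B | remark | time |
|---|---|---|---|---|---|
| oak | 0.021 M | 0.075 M | 0.20 M | run made earlier |  |
| alder | 0.078 M | 0.075 M | 0.20 M | run made earlier |  |
| ash | 0.18 M | 0.075 M | 0.20 M | run made earlier |  |
| Wednesday's | 0.025 M | 0.0750 M | 0.200 M |  | 15 h |
| Monday's | 0.050 M | 0.0750 M | 0.200 M |  | 15 h |
| Friday's | 0.10 M | 0.0750 M | 0.200 M |  | 15 h |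
| Sunday's | 0.20 M | 0.0750 M | 0.200 M |  | 15 h |

- oak (time / h: target / %): 1.00: 37.1; 2.50: 47.4; 5.00: 47.3; 8.00: 47.1; 10.0: 48.3
- alder (time / h: target / %): 1.00: 15.0; 2.50: 23.3; 5.00: 25.8; 8.00: 26.0; 10.0: 24.9
- ash (time / h: target / %): 2.00: 7.7; 4.00: 9.8; 6.00: 11.0; 8.00: 10.9; 10.0: 12.1

(standard deviation of a reading: 0.5 percentage points)

- "hardly changes" means that all values lie within two and a half points (for a concentration: within two and a half percent of the largest)

* [target] at the end for Wednesday's, Monday's, Friday's, Sunday's, in this order
* the course of these numbers from the first flask to the last (rises all the way / falls all the way / rises, then falls / falls, then rises / hardly changes)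

Take first the main step by itself, starting material going to target. Each molecule then has the same chance whatever the charge, so the percent stays put and [target] grows in step with the charge. That is the zero of our scale, and we measure the departure from it by the order of the row: the change in ln[target] at the end per change in ln(charge) between neighbouring flasks, which is 1 for the main step by itself. Now add one more process, a loss in which two molecules derived from the starting material meet. With a fixed supply of partner, such a loss brings the order towards 0.5, and from oak to alder the order reads 0.527. Then add the rest, whatever further stops the target rising with the charge: from alder to ash the order reads 0.0272.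

Our own reckoning carries these orders from the nearest run. With the first order from oak, Wednesday's flask gets 0.0110 M and Monday's 0.0158 M. With the second order, Friday's flask gets 0.0201 M from alder and Sunday's 0.0205 M from ash. That row rises all the way. The forecast differs in its shape: it gives 0.0113 M, 0.017 M, 0.0211 M and 0.0205 M, rises, then falls, and says “The final fall is small and uncertain”.

The flasks give 0.0112 M, 0.0165 M, 0.0220 M and 0.0180 M, rises, then falls, turning at 0.15 M.

    starting material + partner B → open intermediate (k = 0.210 M⁻¹ min⁻¹)
    partner B + partner A → second intermediate (k = 0.0270 M⁻¹ min⁻¹)
    open intermediate + second intermediate → target (k = 11.0 M⁻¹ min⁻¹)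
    2 open intermediate → homo product (k = 8.90 M⁻¹ min⁻¹)
    open intermediate → decomposed reagent (k = 0.0300 min⁻¹)

The order reads 0.559 from Wednesday's to Monday's flask, against our 0.527, then 0.36 at Friday's, and −0.290 from Friday's to Sunday's. In Wednesday's flask, the step from starting material and partner B to open intermediate had 96% of its turnover up to 15 h behind it after 1.50 h, the step from partner B and partner A 35%. In Sunday's flask partner B, the limiting reagent, stood at 1.21% of its charge at 7.50 h and 0.092% at 15.0 h, when target held 9.00% of the starting material charged.

Readings and results are simulated for substances that don't exist; the scatter is artificial.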